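Remarks before the route
- Numbering: carotenoid locants are used throughout. Diene ring C1–C6 (C1 = C(CH3)2, C5 = C–CH3, C6 = exocyclic alkene carbon), chain C7–C15 and C15'–C7' (methyls on C9, C13, C13', C9'), hydroxy ring C1'–C6' (C3' = carbinol carbon).
- Assumption: crocetin dialdehyde 7, ketoisophorone 1 and 2,6-dimethylphenol 4 are taken as purchasable. All polyenes are handled under argon, in dim light, with triethylamine-deactivated silica.

## Analysis of the target

The target is a C40 retro-carotenoid, C40H52O. An 18-carbon chain C7–C7' joins a 1,1,5-trimethylcyclohexa-2,4-diene ring (C1–C6) and a 3'-hydroxy-1',1',5'-trimethylcyclohex-4'-ene ring (C1'–C6') through the exocyclic double bonds C6=C7 and C6'=C7'. All thirteen C=C bonds are conjugated and the central C15–C15' bond is single. The only stereocentre is C3' (S). It is allylic to C4'=C5' and so to the whole polyene, which makes the C3'–O bond easy to ionise, and it must be set by a reagent because nothing else in the molecule can relay it. The eight chain double bonds C8=C9 to C9'=C8' are E. At both exocyclic bonds the chain carbon C8 (C8') lies on the side of C1 (C1'); by CIP this is 6Z on the diene ring and 6'E on the hydroxy ring, the same spatial arrangement. The hard bonds are C6=C7 and C6'=C7': trisubstituted alkenes on ring carbons flanked by a quaternary carbon and a methyl-bearing sp2 carbon, where carbonyl olefination is poor. The diene ring is a 6-alkylidenecyclohexa-2,4-diene (a blocked isotoluene), so any cation at C6 or C2 can aromatise by a 1,2-shift of a C1 methyl group. The feature that decides the strategy is that C6 and C6' are the two ends of one even conjugated system. The polyene is therefore the two-electron-reduced, doubly deoxygenated form of a C6,C6'-diol whose nine chain double bonds sit one position over (C7=C8 to C8'=C7'). In addition, the ring C1–C6 is 2,6-dimethylphenol methylated on a ring carbon.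

## Retrosynthetic reasoning

15 from 14. Only the O–Si bond at C3' is cut. The oxygen must be a silyl ether during the titanium step: a free alkoxide at C3' would end up as an allylic titanium alkoxide in the retro-polyene and be deoxygenated. Fluoride removes the group under basic conditions, which the acid-labile product tolerates.

14 from 13 (key disconnection). No σ-bond of the skeleton is cut; the two exocyclic π-bonds C6=C7 and C6'=C7' are traced back to two tertiary C–O bonds at C6 and C6' of the nonaene diol 13. The cut is made here because these are the bonds that resist direct construction, whereas the C6–O carbinols come from additions to ketones that cannot enolise at the α-carbon. Both rings enter with their final alkene pattern, so no proton has to be removed regioselectively and no cation is needed. The forward reaction must remove two oxygens with two electrons, 20 atoms apart, and move nine double bonds by one position.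

13 from 12. The C7=C8 and C7'=C8' E-alkenes are traced back to triple bonds. A tertiary propargylic alkoxide directs trans-hydroalumination, so each E-alkene comes for free from the carbinol that sits next to it.

12 from 10 and 6; 10 from 8 and 3. The σ-bonds C6–C7 and C6'–C7' are cut. This splits C40 into two C9 ring ketones and one symmetrical C22 diyne. The forward reactions are 1,2-additions of acetylides to hindered carbonyl groups. The carbinol centres they create need no control because both become sp2 in the key step. Ketone 3 is added first because its adduct is robust; the acid-labile dienol from 6 is made last.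

8 from 7. C7 and C7' are removed as one-carbon units from the aldehyde carbons C8 and C8' of 7, which already holds the seven E double bonds and four methyl groups of the chain.

6 from 4 via 5. The bond between C1 and one of its methyl groups is cut. This is a dearomatisation: C-methylation of phenoxide 5 at the ortho carbon that already bears a methyl group gives the 6,6-dimethyl dienone, which cannot return to a phenol.

3 from 2 from 1. The C3'–H bond is cut. An enantioselective transfer hydrogenation of the unhindered carbonyl of 1 sets the only stereocentre, and silylation follows.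

## Alternatives that were turned down

Alternative 1: The textbook carotenoid disconnection at C11=C12 and C11'=C12' of the normal-pattern isomer. Two Wittig reactions of phosphonium salts A2 and A3 with the central dialdehyde A4 would give the normal-pattern carotenol A1. A dehydrogenation (N-bromosuccinimide, then base) would then remove H from C2 and C4' and shift all double bonds. It was turned down for three reasons. A2 and A3 each need a ring-to-chain elaboration of six or more steps. The two different Wittig reactions on symmetrical A4 are statistical. The last step must pick two specific allylic hydrogens, C2–H next to the quaternary C1 and C4'–H, among many allylic CH2 and CH3 positions of a dodecaene, so the retro pattern is left to the least controllable reaction of the route.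

Alternative 2: Disconnection of the central C15–C15' sp2–sp2 bond. A Stille coupling of the retro-C20 iodide A5 with the retro-C20 stannane A6 would join the halves. It was turned down because the coupling builds the easy bond. Each partner already contains an exocyclic C6=C7 bond, so the hard problem must be solved twice, on C20 polyenes that carry iodine or tin at the end of a hexaene or heptaene. Such compounds are prone to protodestannylation, light-induced isomerisation and, for A6, aromatisation of the diene ring. The step count roughly doubles.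

Alternative 3: Oxidative formation of C15–C15' by anodic tail-to-tail dehydrodimerisation of the terminal-vinyl retro-polyenes A7 and A8. The closest known reaction type is the anodic dehydrodimerisation of 1,1-diarylethylenes to tetraarylbutadienes. It was turned down on mechanistic grounds. A7 and A8 have nearly equal oxidation potentials, so homo- and cross-coupling would be statistical. The C40 product, with thirteen conjugated double bonds, is oxidised more easily than either monomer and would be consumed at the anode. The radical cations carry spin density at ring C4 as well as at C15. The protons released at the anode meet an ionisable allylic C3'–O bond and a diene ring prone to methyl shift. A7 and A8 would still need their own C6=C7 construction.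

Key step: step 8

## Route

Step 1
Reactants: 1 2,6,6-trimethylcyclohex-2-ene-1,4-dione (ketoisophorone)
Product: 2 (4S)-4-hydroxy-2,6,6-trimethylcyclohex-2-en-1-one ((S)-phorenol)
Conditions: RuCl[(S,S)-TsDPEN](p-cymene) (1 mol%), i-PrOH, rt
Reagents that add atoms: none
Why: Noyori-type asymmetric transfer hydrogenation through the six-membered Ru–H/N–H transition state; only the unhindered C4 carbonyl reacts because C1 is flanked by C(CH3)2 and the methyl-bearing alkene carbon; with the alkene taking the place of the aryl group in the usual model the (S,S)-catalyst should give the (S)-carbinol (the mirror-image catalyst is used if the sense proves opposite), and this centre becomes C3' of the target.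

Step 2
Reactants: 2 (S)-phorenol
Product: 3 (4S)-4-[(tert-butyldimethylsilyl)oxy]-2,6,6-trimethylcyclohex-2-en-1-one
Conditions: TBSCl, imidazole, DMF, rt
Reagents that add atoms: tert-butyldimethylsilyl chloride, CC(C)(C)[Si](C)(C)Cl
Why: Standard silylation of a secondary allylic alcohol; no bond to the stereocentre is broken, the acidic OH is removed before the acetylide addition, and the silyl ether keeps the C3' oxygen off aluminium and titanium in steps 7 and 8.

Step 3
Reactants: 4 2,6-dimethylphenol
Product: 6 2,6,6-trimethylcyclohexa-2,4-dien-1-one, via lithium 2,6-dimethylphenoxide 5 (not isolated)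
Conditions: n-BuLi, toluene, 0 °C to rt; then MeI (excess), 100 °C, sealed vessel
Reagents that add atoms: iodomethane, CI
Why: Alkylative dearomatisation: the tightly aggregated lithium phenoxide in a non-polar solvent is methylated on the ortho carbon that already bears a methyl group, and the resulting 6,6-dimethyl dienone cannot tautomerise back to a phenol; the O-methylated by-product is removed by distillation and 6 is used fresh because it should dimerise slowly by Diels–Alder reaction.

Step 4
Reactants: 7 crocetin dialdehyde ((2E,4E,6E,8E,10E,12E,14E)-2,6,11,15-tetramethylhexadeca-2,4,6,8,10,12,14-heptaenedial)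
Product: 8 (3E,5E,7E,9E,11E,13E,15E)-3,7,12,16-tetramethyloctadeca-3,5,7,9,11,13,15-heptaene-1,17-diyne
Conditions: TMSCHN2 (2.5 equiv), n-BuLi (2.5 equiv), THF, −78 °C; then 7, −78 °C to rt; H2O
Reagents that add atoms: trimethylsilyldiazomethane, C[Si](C)(C)C=[N+]=[N-]
Why: Colvin homologation at both ends: addition of the lithiated diazo reagent to each aldehyde, Peterson-type loss of silanolate and loss of N2 give an alkylidene carbene whose 1,2-hydrogen shift delivers the terminal alkyne (new carbons C7 and C7'); the aprotic conditions suit enals and the seven E double bonds are not touched.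

Step 5
Reactants: 8 C22 heptaene-diyne (3 equiv); 3 silyloxy enone
Product: 10 (4S)-4-[(tert-butyldimethylsilyl)oxy]-2,6,6-trimethyl-1-[(3E,5E,7E,9E,11E,13E,15E)-3,7,12,16-tetramethyloctadeca-3,5,7,9,11,13,15-heptaene-1,17-diyn-1-yl]cyclohex-2-en-1-ol (C6' epimers), via mono-lithium acetylide 9 (not isolated)
Conditions: n-BuLi (1.05 equiv rel. to 3), THF, −78 °C; then 3, −78 to −20 °C; aq. NH4Cl
Reagents that add atoms: none
Why: 1,2-Addition of a lithium acetylide to a hindered enone that has no α-hydrogen, well precedented for 2,6,6-trimethylcyclohexenones; the excess of 8 keeps the reaction at mono-addition and is recovered; γ-deprotonation at C3' should be slow with the weakly basic acetylide at low temperature, and the new C6' carbinol centre may form as a mixture because it becomes sp2 in step 8.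

Step 6
Reactants: 10 mono-adduct; 6 2,6,6-trimethylcyclohexa-2,4-dien-1-one (1.5 equiv)
Product: 12 bis-propargylic diol, 10 carrying at its terminal alkyne carbon the 1-hydroxy-2,6,6-trimethylcyclohexa-2,4-dien-1-yl group (C6 and C6' epimers), via dilithium alkoxide-acetylide 11 (not isolated)
Conditions: n-BuLi (2.1 equiv), THF, −78 °C; then 6, −78 to −40 °C; aq. NH4Cl (pH 7–8)
Reagents that add atoms: none
Why: Second acetylide addition; the hard lithium acetylide should attack the carbonyl carbon of the dienone (no α-hydrogen, so no enolisation) in preference to the diene termini; the dienol product is kept away from acid to avoid the dienol–benzene rearrangement, and its C6 centre again needs no control.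

Step 7
Reactants: 12 bis-propargylic diol
Product: 13 1-[(1E,3E,5E,7E,9E,11E,13E,15E,17E)-18-[(4S)-4-[(tert-butyldimethylsilyl)oxy]-1-hydroxy-2,6,6-trimethylcyclohex-2-en-1-yl]-3,7,12,16-tetramethyloctadeca-1,3,5,7,9,11,13,15,17-nonaen-1-yl]-2,6,6-trimethylcyclohexa-2,4-dien-1-ol (C6 and C6' epimers)
Conditions: Red-Al (6 equiv), THF, 0 °C to rt; aq. Rochelle salt
Reagents that add atoms: none
Why: Alkoxide-directed trans-hydroalumination of both tertiary propargylic alcohols, the standard way to E-allylic alcohols from 6-hydroxy-7-yne end groups; it should give the 7E and 7'E alkenes, while the heptaene, which has no directing alkoxide, and the silyl ether stay untouched.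

Step 8
Reactants: 13 nonaene-6,6'-diol
Product: 14 3'-O-(tert-butyldimethylsilyl) ether of the target (all-E chain, C8 and C8' syn to C1 and C1')
Conditions: TiCl3 (6 equiv), LiAlH4 (3 equiv), THF, 0 °C to reflux (reagent formation); then 13, 0 °C to rt; aq. K2CO3, Celite; then I2 (cat.), hexane, daylight, rt, isolation of the all-E isomer by crystallisation or chromatography
Reagents that add atoms: none
Why: Proposed new method: a 1,20-reductive elimination through nine conjugated double bonds, whose closest known reaction types are the low-valent-titanium reductive elimination of 2-ene-1,4-diols to 1,3-dienes (and of the 1,6-vinylogues to trienes) and the reductive elimination of π-bridged diols to cumulenes and quinodimethanes. Mechanistically, 13 is bound as its titanium dialkoxide, the tertiary bis-allylic C6–O bond is cleaved by inner-sphere electron transfer to a radical (or its titanium-bound allyl form) delocalised from C2 through the chain to C7', and this species expels the remote C6'–O–Ti group in a vinylogous β-elimination, so that C6=C7 and C6'=C7' form, both oxygens end on titanium and the nine chain double bonds move by one position. No ring is closed and no stereocentre is created: C3' keeps its configuration because its oxygen is a silyl ether that cannot bind titanium, and the C6 and C6' carbinol centres become sp2. The first selectivity needed is elimination instead of simple deoxygenation of one end, which the conjugated leaving group at the far end of the delocalised intermediate should secure. The second is a radical or organometallic course and not a cationic one, which the hydridic, basic medium should secure and which avoids the 1,2-methyl shift (aromatisation) of a C6 cation of the diene ring and ionisation at C3'. The third is geometry: the new double bonds C8=C9 to C9'=C8' inherit E from the s-trans single bonds of the all-E nonaene, and the exocyclic bonds are expected to prefer the arrangement with C8 and C8' syn to C1 and C1' that is found in anhydroretinol-type retro-polyenes. The iodine/light treatment is the usual stereomutation of carotenoids; it should convert minor Z isomers into an equilibrium mixture from which the all-E isomer is collected, and the remainder is re-equilibrated.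

Step 9
Reactants: 14 silyl ether of the target
Product: 15 target, (3'S)-2,3,4',5'-tetradehydro-4,5'-retro-β,β-caroten-3'-ol
Conditions: TBAF, THF, 0 °C to rt; H2O
Reagents that add atoms: none
Why: Fluoride cleavage of a secondary TBS ether under basic, non-ionising conditions; acid is avoided because the C3'–O bond is now allylic to the whole polyene and the diene ring could aromatise; the configuration at C3' is not affected.

## Compound list

1 | 2,6,6-trimethylcyclohex-2-ene-1,4-dione (ketoisophorone) | O=C1C(C)=CC(=O)CC1(C)C | starting material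
2 | (4S)-4-hydroxy-2,6,6-trimethylcyclohex-2-en-1-one | O=C1C(C)=C[C@@H](O)CC1(C)C | intermediate
3 | (4S)-4-[(tert-butyldimethylsilyl)oxy]-2,6,6-trimethylcyclohex-2-en-1-one | O=C1C(C)=C[C@@H](O[Si](C)(C)C(C)(C)C)CC1(C)C | intermediate
4 | 2,6-dimethylphenol | Cc1cccc(C)c1O | starting material
5 | lithium 2,6-dimethylphenoxide | [Li+].[O-]c1c(C)cccc1C | intermediate (not isolated)
6 | 2,6,6-trimethylcyclohexa-2,4-dien-1-one | O=C1C(C)=CC=CC1(C)C | intermediate
7 | crocetin dialdehyde | O=C/C(C)=C/C=C/C(C)=C/C=C/C=C(C)/C=C/C=C(C)/C=O | starting material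
8 | (3E,5E,7E,9E,11E,13E,15E)-3,7,12,16-tetramethyloctadeca-3,5,7,9,11,13,15-heptaene-1,17-diyne | C#C/C(C)=C/C=C/C(C)=C/C=C/C=C(C)/C=C/C=C(C)/C#C | intermediate
9 | mono-lithium acetylide of 8 | [Li+].[C-]#C/C(C)=C/C=C/C(C)=C/C=C/C=C(C)/C=C/C=C(C)/C#C | intermediate (not isolated)
10 | (4S)-4-[(tert-butyldimethylsilyl)oxy]-2,6,6-trimethyl-1-[(3E,5E,7E,9E,11E,13E,15E)-3,7,12,16-tetramethyloctadeca-3,5,7,9,11,13,15-heptaene-1,17-diyn-1-yl]cyclohex-2-en-1-ol (C6' epimers) | OC1(C#C/C(C)=C/C=C/C(C)=C/C=C/C=C(C)/C=C/C=C(C)/C#C)C(C)=C[C@@H](O[Si](C)(C)C(C)(C)C)CC1(C)C | intermediate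
11 | dilithium alkoxide-acetylide of 10 | [Li+].[Li+].[O-]C1(C#C/C(C)=C/C=C/C(C)=C/C=C/C=C(C)/C=C/C=C(C)/C#[C-])C(C)=C[C@@H](O[Si](C)(C)C(C)(C)C)CC1(C)C | intermediate (not isolated)
12 | bis-propargylic diol: 1-[18-[(4S)-4-[(tert-butyldimethylsilyl)oxy]-1-hydroxy-2,6,6-trimethylcyclohex-2-en-1-yl]-3,7,12,16-tetramethyloctadeca-3,5,7,9,11,13,15-heptaene-1,17-diyn-1-yl]-2,6,6-trimethylcyclohexa-2,4-dien-1-ol (all-E chain; C6 and C6' epimers) | OC1(C#C/C(C)=C/C=C/C(C)=C/C=C/C=C(C)/C=C/C=C(C)/C#CC2(O)C(C)=CC=CC2(C)C)C(C)=C[C@@H](O[Si](C)(C)C(C)(C)C)CC1(C)C | intermediate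
13 | nonaene-6,6'-diol: 1-[(1E,3E,5E,7E,9E,11E,13E,15E,17E)-18-[(4S)-4-[(tert-butyldimethylsilyl)oxy]-1-hydroxy-2,6,6-trimethylcyclohex-2-en-1-yl]-3,7,12,16-tetramethyloctadeca-1,3,5,7,9,11,13,15,17-nonaen-1-yl]-2,6,6-trimethylcyclohexa-2,4-dien-1-ol (C6 and C6' epimers) | OC1(/C=C/C(C)=C/C=C/C(C)=C/C=C/C=C(C)/C=C/C=C(C)/C=C/C2(O)C(C)=CC=CC2(C)C)C(C)=C[C@@H](O[Si](C)(C)C(C)(C)C)CC1(C)C | intermediate
14 | 3'-O-(tert-butyldimethylsilyl) ether of (3'S)-2,3,4',5'-tetradehydro-4,5'-retro-β,β-caroten-3'-ol | CC1=CC=CC(C)(C)\C1=C/C=C(C)/C=C/C=C(C)/C=C/C=C/C(C)=C/C=C/C(C)=C/C=C1/C(C)=C[C@@H](O[Si](C)(C)C(C)(C)C)CC1(C)C | intermediate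
15 | (3'S)-2,3,4',5'-tetradehydro-4,5'-retro-β,β-caroten-3'-ol (all-E chain; C8 and C8' syn to C1 and C1') | CC1=CC=CC(C)(C)\C1=C/C=C(C)/C=C/C=C(C)/C=C/C=C/C(C)=C/C=C/C(C)=C/C=C1/C(C)=C[C@@H](O)CC1(C)C | target

## Step count and least certain steps

Total step count: 9. Longest linear sequence: 7 steps (steps 1, 2, 5, 6, 7, 8, 9, from 1 to 15).

Step 8 (key step, proposed new method). What may go wrong:
- Cleavage of only one C–O bond followed by protonation of the delocalised intermediate, which is over-reduction instead of elimination, because the second oxygen is 20 atoms away.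
- Lewis-acid-induced ionisation at C6 of the diene ring with methyl migration and aromatisation.
- Incomplete geometric convergence at the two exocyclic double bonds.

Fallback (known chemistry, redox-neutral instead of reductive; sets out from 8 and 6, comes back at 14). The hydroxy ring is brought in one oxidation level lower, so that two dehydrations replace the reduction.
- Commercial (4R,6R)-4-hydroxy-2,2,6-trimethylcyclohexanone is silylated to the silyloxy ketone F1.
- Acetylide 9 adds to F1 to give the propargylic carbinol F2.
- Red-Al reduces the hydroxy-directed triple bond to the E-allylic carbinol F3; the terminal alkyne is left alone.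
- Burgess reagent removes water across C5'–C6', the only position with a β-hydrogen, to give the normal-pattern 5',6'-ene enyne F4.
- The lithium acetylide of F4 adds to 6 to give the propargylic dienol F5.
- Red-Al gives the allylic dienol F6.
- Sulfonylation of the C6 hydroxyl in the presence of base (MsCl, Et3N, −40 °C) ionises the C6–O bond, and H-4' is removed through the eleven conjugated double bonds to give 14. This is the known vinylogous dehydration that converts retinol into anhydroretinol and 4-hydroxy-β-carotene into its retro-dehydro derivative.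

Step 6. What may go wrong:
- Diels–Alder dimerisation of 6 or attack at its diene termini before carbonyl addition.
- Dienol–benzene rearrangement of the adduct on work-up or chromatography, because the tertiary dienol ionises very easily.

Fallback (sets out from 10, comes back at 15). The diene ring is carried as a latent hydroxy ring.
- The dilithio species 11 is added to a second equivalent of 3 to give the bis-carbinol F7.
- Red-Al gives the nonaene diol F8.
- The titanium elimination of step 8 gives the bis-silyl ether F9.
- Fluoride gives the (3S,3'S)-diol F10 (eschscholtzxanthin).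
- Controlled acid-induced loss of one molecule of water from F10 (HCl in CHCl3, short contact), the known conversion of this diol into its anhydro compound, gives 15. Unchanged F10 is recycled.

Step 7. What may go wrong:
- Hydride delivery with loss of the tertiary alkoxide (SN2'-type), which leads to allene or cumulene formation instead of hydroalumination. The risk is highest at the dienol end, where the leaving alkoxide is bis-allylic.

Fallback (sets out from 8, comes back at 13). The alkyne reduction is replaced by a syn hydrometalation before the C–C bond formation.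
- Hydrozirconation of 8 with Schwartz reagent and iodinolysis give the bis-(E)-vinyl iodide F11.
- Iodine–lithium exchange at one end (t-BuLi, −100 °C) and addition to 3 give the iodo-nonaenyl carbinol F12.
- Deprotonation, a second exchange on F12 and addition to 6 give 13 directly, with 7E and 7'E fixed by the hydrozirconation.

Step 4. What may go wrong:
- Sluggish addition to the vinylogous, weakly electrophilic aldehyde groups.
- Trapping of the intermediate alkylidene carbene by the neighbouring polyene instead of the 1,2-hydrogen shift.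

Fallback (sets out from 7, comes back at 8). Corey–Fuchs sequence without a free carbene.
- CBr4, PPh3 and Zn convert 7 into the bis(dibromoalkene) F13.
- n-BuLi (4.2 equiv, −78 °C) converts F13 by halogen–metal exchange and rearrangement into the bis-acetylide, which gives 8 on protonation.

## Further compounds

F1 | step 8 | (4R,6R)-4-[(tert-butyldimethylsilyl)oxy]-2,2,6-trimethylcyclohexan-1-one | O=C1[C@H](C)C[C@@H](O[Si](C)(C)C(C)(C)C)CC1(C)C
F2 | step 8 | (4R,6R)-4-[(tert-butyldimethylsilyl)oxy]-2,2,6-trimethyl-1-[(3E,5E,7E,9E,11E,13E,15E)-3,7,12,16-tetramethyloctadeca-3,5,7,9,11,13,15-heptaene-1,17-diyn-1-yl]cyclohexan-1-ol (C1 epimers) | OC1(C#C/C(C)=C/C=C/C(C)=C/C=C/C=C(C)/C=C/C=C(C)/C#C)[C@H](C)C[C@@H](O[Si](C)(C)C(C)(C)C)CC1(C)C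
F3 | step 8 | (4R,6R)-4-[(tert-butyldimethylsilyl)oxy]-2,2,6-trimethyl-1-[(1E,3E,5E,7E,9E,11E,13E,15E)-3,7,12,16-tetramethyloctadeca-1,3,5,7,9,11,13,15-octaen-17-yn-1-yl]cyclohexan-1-ol (C1 epimers) | OC1(/C=C/C(C)=C/C=C/C(C)=C/C=C/C=C(C)/C=C/C=C(C)/C#C)[C@H](C)C[C@@H](O[Si](C)(C)C(C)(C)C)CC1(C)C
F4 | step 8 | tert-butyldimethyl{[(1R)-3,5,5-trimethyl-4-[(1E,3E,5E,7E,9E,11E,13E,15E)-3,7,12,16-tetramethyloctadeca-1,3,5,7,9,11,13,15-octaen-17-yn-1-yl]cyclohex-3-en-1-yl]oxy}silane | C#C/C(C)=C/C=C/C(C)=C/C=C/C=C(C)/C=C/C=C(C)/C=C/C1=C(C)C[C@@H](O[Si](C)(C)C(C)(C)C)CC1(C)C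
F5 | step 8 | 1-[(3E,5E,7E,9E,11E,13E,15E,17E)-18-[(4R)-4-[(tert-butyldimethylsilyl)oxy]-2,6,6-trimethylcyclohex-1-en-1-yl]-3,7,12,16-tetramethyloctadeca-3,5,7,9,11,13,15,17-octaen-1-yn-1-yl]-2,6,6-trimethylcyclohexa-2,4-dien-1-ol (C6 epimers) | OC1(C#C/C(C)=C/C=C/C(C)=C/C=C/C=C(C)/C=C/C=C(C)/C=C/C2=C(C)C[C@@H](O[Si](C)(C)C(C)(C)C)CC2(C)C)C(C)=CC=CC1(C)C
F6 | step 8 | 1-[(1E,3E,5E,7E,9E,11E,13E,15E,17E)-18-[(4R)-4-[(tert-butyldimethylsilyl)oxy]-2,6,6-trimethylcyclohex-1-en-1-yl]-3,7,12,16-tetramethyloctadeca-1,3,5,7,9,11,13,15,17-nonaen-1-yl]-2,6,6-trimethylcyclohexa-2,4-dien-1-ol (C6 epimers) | OC1(/C=C/C(C)=C/C=C/C(C)=C/C=C/C=C(C)/C=C/C=C(C)/C=C/C2=C(C)C[C@@H](O[Si](C)(C)C(C)(C)C)CC2(C)C)C(C)=CC=CC1(C)C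
F7 | step 6 | bis-propargylic diol from 10 and 3: 1,1'-[(3E,5E,7E,9E,11E,13E,15E)-3,7,12,16-tetramethyloctadeca-3,5,7,9,11,13,15-heptaene-1,17-diyne-1,18-diyl]bis[(4S)-4-[(tert-butyldimethylsilyl)oxy]-2,6,6-trimethylcyclohex-2-en-1-ol] (carbinol epimers) | OC1(C#C/C(C)=C/C=C/C(C)=C/C=C/C=C(C)/C=C/C=C(C)/C#CC2(O)C(C)=C[C@@H](O[Si](C)(C)C(C)(C)C)CC2(C)C)C(C)=C[C@@H](O[Si](C)(C)C(C)(C)C)CC1(C)C
F8 | step 6 | 1,1'-[(1E,3E,5E,7E,9E,11E,13E,15E,17E)-3,7,12,16-tetramethyloctadeca-1,3,5,7,9,11,13,15,17-nonaene-1,18-diyl]bis[(4S)-4-[(tert-butyldimethylsilyl)oxy]-2,6,6-trimethylcyclohex-2-en-1-ol] (carbinol epimers) | OC1(/C=C/C(C)=C/C=C/C(C)=C/C=C/C=C(C)/C=C/C=C(C)/C=C/C2(O)C(C)=C[C@@H](O[Si](C)(C)C(C)(C)C)CC2(C)C)C(C)=C[C@@H](O[Si](C)(C)C(C)(C)C)CC1(C)C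
F9 | step 6 | (3S,3'S)-3,3'-bis[(tert-butyldimethylsilyl)oxy]-4',5'-didehydro-4,5'-retro-β,β-carotene | CC1=C[C@@H](O[Si](C)(C)C(C)(C)C)CC(C)(C)\C1=C/C=C(C)/C=C/C=C(C)/C=C/C=C/C(C)=C/C=C/C(C)=C/C=C1/C(C)=C[C@@H](O[Si](C)(C)C(C)(C)C)CC1(C)C
F10 | step 6 | (3S,3'S)-4',5'-didehydro-4,5'-retro-β,β-carotene-3,3'-diol (eschscholtzxanthin) | CC1=C[C@@H](O)CC(C)(C)\C1=C/C=C(C)/C=C/C=C(C)/C=C/C=C/C(C)=C/C=C/C(C)=C/C=C1/C(C)=C[C@@H](O)CC1(C)C
F11 | step 7 | (1E,3E,5E,7E,9E,11E,13E,15E,17E)-1,18-diiodo-3,7,12,16-tetramethyloctadeca-1,3,5,7,9,11,13,15,17-nonaene | I/C=C/C(C)=C/C=C/C(C)=C/C=C/C=C(C)/C=C/C=C(C)/C=C/I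
F12 | step 7 | (4S)-4-[(tert-butyldimethylsilyl)oxy]-1-[(1E,3E,5E,7E,9E,11E,13E,15E,17E)-18-iodo-3,7,12,16-tetramethyloctadeca-1,3,5,7,9,11,13,15,17-nonaen-1-yl]-2,6,6-trimethylcyclohex-2-en-1-ol (C1 epimers) | OC1(/C=C/C(C)=C/C=C/C(C)=C/C=C/C=C(C)/C=C/C=C(C)/C=C/I)C(C)=C[C@@H](O[Si](C)(C)C(C)(C)C)CC1(C)C
F13 | step 4 | (3E,5E,7E,9E,11E,13E,15E)-1,1,18,18-tetrabromo-3,7,12,16-tetramethyloctadeca-1,3,5,7,9,11,13,15,17-nonaene | BrC(Br)=C/C(C)=C/C=C/C(C)=C/C=C/C=C(C)/C=C/C=C(C)/C=C(Br)Br
A1 | alternative 1 | (3R)-3',4'-didehydro-β,β-caroten-3-ol | CC1=C(/C=C/C(C)=C/C=C/C(C)=C/C=C/C=C(C)/C=C/C=C(C)/C=C/C2=C(C)C[C@@H](O)CC2(C)C)C(C)(C)CC=C1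
A2 | alternative 1 | [(2E,4E)-5-[(4R)-4-hydroxy-2,6,6-trimethylcyclohex-1-en-1-yl]-3-methylpenta-2,4-dien-1-yl]triphenylphosphonium bromide | CC1=C(/C=C/C(C)=C/C[P+](c2ccccc2)(c2ccccc2)c2ccccc2)C(C)(C)C[C@H](O)C1.[Br-]
A3 | alternative 1 | [(2E,4E)-3-methyl-5-(2,6,6-trimethylcyclohexa-1,3-dien-1-yl)penta-2,4-dien-1-yl]triphenylphosphonium bromide | CC1=C(/C=C/C(C)=C/C[P+](c2ccccc2)(c2ccccc2)c2ccccc2)C(C)(C)CC=C1.[Br-]
A4 | alternative 1 | (2E,4E,6E)-2,7-dimethylocta-2,4,6-trienedial | O=C/C(C)=C/C=C/C=C(C)/C=O
A5 | alternative 2 | tert-butyl{[(1S,4E)-4-[(2E,4E,6E,8E)-9-iodo-3,7-dimethylnona-2,4,6,8-tetraen-1-ylidene]-3,5,5-trimethylcyclohex-2-en-1-yl]oxy}dimethylsilane | I/C=C/C(C)=C/C=C/C(C)=C/C=C1/C(C)=C[C@@H](O[Si](C)(C)C(C)(C)C)CC1(C)C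
A6 | alternative 2 | tributyl[(1E,3E,5E,7E)-3,7-dimethyl-9-(2,6,6-trimethylcyclohexa-2,4-dien-1-ylidene)nona-1,3,5,7-tetraen-1-yl]stannane (chain syn to the ring C(CH3)2) | CC1=CC=CC(C)(C)\C1=C/C=C(C)/C=C/C=C(C)/C=C/[Sn](CCCC)(CCCC)CCCC
A7 | alternative 3 | (1S,4E)-4-[(2E,4E,6E)-3,7-dimethylnona-2,4,6,8-tetraen-1-ylidene]-3,5,5-trimethylcyclohex-2-en-1-ol | C=C/C(C)=C/C=C/C(C)=C/C=C1/C(C)=C[C@@H](O)CC1(C)C
A8 | alternative 3 | 6-[(2E,4E,6E)-3,7-dimethylnona-2,4,6,8-tetraen-1-ylidene]-1,5,5-trimethylcyclohexa-1,3-diene (chain syn to the ring C(CH3)2) | CC1=CC=CC(C)(C)\C1=C/C=C(C)/C=C/C=C(C)/C=C
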